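**Strategy.** Rings A and B are disconnected together at C4–C5, C9–C10 and C8–O (labdane numbering). The key step is a Mn(III)-mediated oxidative radical bicyclisation of an acyclic (E,E)-diene α-methyl-β-keto ester, terminated by a tert-butyl ester on the chain that captures oxidised C8 as a δ-lactone (C13–O–C8), a ring absent from the target. This single step closes both carbocycles and sets C4, C5, C10, C9 and C8. It exploits the axial, oxygenated C19 on quaternary C4 (born as the keto ester radical) and the trans relation of the C8 oxygen to the C9 chain (the lactone tether). An 8-phenylmenthyl ester, which ends as C19, controls the absolute sense; the lactone carbonyl becomes C13 of the diene.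

Key step: step 6

Remark on numbering: labdane numbering is used for all cyclised compounds; α is the face opposite the C10 methyl group (C20).

Assumption: the (1R,2S,5R)-8-phenylmenthyl ester is taken to shield the face of the non-chelated keto ester radical (ester C=O s-cis to C3) that would lead to the enantiomeric series, so that the natural 5R,10S series forms. This sense is not secured by the model alone; should the first cyclisation show the opposite sense, the enantiomeric auxiliary is used with no other change.

**Step 1**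
Reactants: 1 geranyl bromide; 2 tert-butyl acetate
Product: 3 tert-butyl (4E)-5,9-dimethyldeca-4,8-dienoate
Conditions: LDA (1.1 equiv), THF, −78 °C; then 1, DMPU, −78 → 0 °C
Reagents that add atoms: none
Why: Alkylation of the lithium ester enolate (SN2) at the primary allylic bromide is fast at low temperature and leaves the 2E-alkene of 1 untouched, which becomes the C8=C9 alkene of the cyclisation substrate.

**Step 2**
Reactants: 3 tert-butyl (4E)-5,9-dimethyldeca-4,8-dienoate
Product: 4 tert-butyl (4E,8E)-10-hydroxy-5,9-dimethyldeca-4,8-dienoate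
Conditions: SeO2 (0.3 equiv), t-BuOOH (70% aq., 3 equiv), salicylic acid (cat.), CH2Cl2, rt, stopped at partial conversion
Reagents that add atoms: selenium dioxide, O=[Se]=O (carries the oxygen); tert-butyl hydroperoxide, CC(C)(C)OO (terminal oxygen source)
Why: Catalytic SeO2 allylic oxidation (ene reaction, then [2,3]-sigmatropic shift) attacks the terminal, most accessible trisubstituted alkene at its (E)-methyl group and returns the E-allylic alcohol, while partial conversion limits over-oxidation and attack at the inner alkene.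

**Step 3**
Reactants: 4 tert-butyl (4E,8E)-10-hydroxy-5,9-dimethyldeca-4,8-dienoate
Product: 5 tert-butyl (4E,8E)-10-bromo-5,9-dimethyldeca-4,8-dienoate
Conditions: CBr4, PPh3, CH2Cl2, 0 °C
Reagents that add atoms: carbon tetrabromide, BrC(Br)(Br)Br
Why: The Appel reaction of a primary allylic alcohol proceeds by SN2 displacement of the oxyphosphonium group without allylic transposition or E/Z scrambling, and the tert-butyl ester is inert.

**Step 4**
Reactants: 6 (−)-8-phenylmenthol; 7 ethyl 2-methyl-3-oxobutanoate
Product: 8 (1R,2S,5R)-8-phenylmenthyl 2-methyl-3-oxobutanoate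
Conditions: DMAP (cat.), toluene, reflux with removal of EtOH
Reagents that add atoms: none
Why: DMAP-catalysed thermal transesterification of an enolisable β-keto ester (through the acylketene) accepts hindered secondary alcohols and is driven by removal of ethanol; the carbinol configuration of 6 is untouched and the α-centre is of no consequence.

**Step 5**
Reactants: 8 (1R,2S,5R)-8-phenylmenthyl 2-methyl-3-oxobutanoate; 5 tert-butyl (4E,8E)-10-bromo-5,9-dimethyldeca-4,8-dienoate
Product: 9 14-tert-butyl 1-[(1R,2S,5R)-8-phenylmenthyl] (6E,10E)-2,6,10-trimethyl-3-oxotetradeca-6,10-dienedioate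
Conditions: LDA (2.1 equiv), THF, −78 → 0 °C; then 5, −78 → 0 °C; aq. NH4Cl
Reagents that add atoms: none
Why: γ-Alkylation of the β-keto ester dianion, whose terminal carbanion reacts by SN2 with the primary allylic bromide faster than it can attack the tert-butyl ester, gives the 6E,10E-diene with the α-methyl-β-keto ester (both α-epimers, which converge in the radical) ready for oxidation.

**Step 6**
Reactants: 9 14-tert-butyl 1-[(1R,2S,5R)-8-phenylmenthyl] (6E,10E)-2,6,10-trimethyl-3-oxotetradeca-6,10-dienedioate
Product: 11 (1R,2S,5R)-8-phenylmenthyl 3-oxo-14,15,16-trinorlabdan-13,8α-olid-19-oate (tricyclic keto lactone), via bicyclic C8 radical 10 (not isolated)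
Conditions: Mn(OAc)3·2H2O (2.2 equiv), degassed AcOH, 25 °C, Ar, no Cu(II)
Reagents that add atoms: none
Why: Mn(III) enolisation and one-electron oxidation of the α-methyl-β-keto ester give the electrophilic tertiary C4 radical, which closes ring A by 6-endo-trig addition to C5 and ring B by 6-endo-trig addition of the resulting C10 radical to C9; the tertiary C8 radical 10 is then oxidised by Mn(III) to the cation, which the tert-butyl ester carbonyl captures in a six-membered closure with loss of isobutene (radical–polar crossover lactonisation). The closest known reaction type is the Mn(III)-based oxidative free-radical polyene cyclisation of 2-alkyl-β-keto esters, joined to the known Mn(III) oxidation of tertiary radicals to cations that a neighbouring ester captures as a lactone. Both ring closures need the 6-endo over the 5-exo mode, which the methyl groups on the inner alkene carbons (C10, C8) and the ketone inside ring A secure. The (E,E)-diene in a chair–chair fold gives the trans ring fusion (5α-H, 10β-CH3) and the equatorial C9 chain (9α-H), and C4 is set by the radical conformer that has the ester anti to the ketone oxygen, which places the ester carbon (C19) axial and cis to C20. The absolute configuration comes from the 8-phenylmenthyl group, whose phenyl ring covers one face of the planar radical so that C5 bonds to the open face. At C8 the tethered carbonyl oxygen should attack the cation on the α-face, because the β-face carries the axial C20 methyl and α-attack leads to the trans-fused δ-lactone, which fixes 8α-O and 8β-CH3; omitting Cu(II) keeps oxidative elimination from competing, and a C10 radical that is oxidised early would still close ring B as a cation to the same C8 cation.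

**Step 7**
Reactants: 11 (1R,2S,5R)-8-phenylmenthyl 3-oxo-14,15,16-trinorlabdan-13,8α-olid-19-oate
Product: 12 (1R,2S,5R)-8-phenylmenthyl 3,3-(ethane-1,2-diyldisulfanediyl)-14,15,16-trinorlabdan-13,8α-olid-19-oate (C3 dithiolane)
Conditions: HS(CH2)2SH, BF3·OEt2, CH2Cl2, 0 °C
Reagents that add atoms: ethane-1,2-dithiol, SCCS
Why: Lewis acid-promoted dithioketalisation is selective for the only ketone, 4,4-disubstituted 3-ketones of this ring system being known to form dithiolanes, and the lactone and the hindered ester should not react at 0 °C.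

**Step 8**
Reactants: 12 C3 dithiolane
Product: 13 (1R,2S,5R)-8-phenylmenthyl 14,15,16-trinorlabdan-13,8α-olid-19-oate
Conditions: Raney Ni (W-2), EtOH, reflux
Reagents that add atoms: none
Why: Raney nickel hydrogenolysis of the C–S bonds (Mozingo reduction) turns C3 into a methylene group at a stage where no alkene is present, and lactone, ester and arene are inert.

**Step 9**
Reactants: 13 (1R,2S,5R)-8-phenylmenthyl 14,15,16-trinorlabdan-13,8α-olid-19-oate
Product: 14 (1R,2S,5R)-8-phenylmenthyl 8α,13-epoxy-13-hydroxy-14,15,16-trinorlabdan-19-oate (lactol, both C13 epimers)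
Conditions: DIBAL-H (1.1 equiv), CH2Cl2, −78 °C; Rochelle salt
Reagents that add atoms: none
Why: DIBAL-H partial reduction at −78 °C stops at the aluminium lactolate of the unhindered δ-lactone, while the C19 ester, flanked by quaternary C4 and the bulky alkoxy group, is not attacked.

**Step 10**
Reactants: 14 lactol
Product: 16 (1R,2S,5R)-8-phenylmenthyl 8α-hydroxy-15,16-dinorlabd-13-yn-19-oate, via open-chain hydroxy aldehyde 15 (not isolated)
Conditions: dimethyl (1-diazo-2-oxopropyl)phosphonate, K2CO3, MeOH, rt → 40 °C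
Reagents that add atoms: dimethyl (1-diazo-2-oxopropyl)phosphonate, CC(=O)C(=[N+]=[N-])P(=O)(OC)OC
Why: In this Seyferth–Gilbert homologation (Ohira–Bestmann variant) the lactol equilibrates with hydroxy aldehyde 15, which is trapped by the diazomethylphosphonate anion formed in methanol, and the alkylidene carbene rearranges to the terminal alkyne (the new carbon becomes C14), while K2CO3/MeOH does not touch the hindered ester or the tertiary alcohol.

**Step 11**
Reactants: 16 (1R,2S,5R)-8-phenylmenthyl 8α-hydroxy-15,16-dinorlabd-13-yn-19-oate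
Product: 17 15,16-dinorlabd-13-yne-8α,19-diol
Conditions: LiAlH4, THF, reflux; aqueous work-up
Reagents that add atoms: none
Why: LiAlH4 reduction of the hindered ester at reflux gives the neopentyl C19 alcohol and returns auxiliary 6, the isolated alkyne and the tertiary alcohol being unaffected and no stereocentre being involved.

**Step 12**
Reactants: 17 15,16-dinorlabd-13-yne-8α,19-diol
Product: 18 labda-13(16),14-diene-8α,19-diol
Conditions: ethylene (1 atm), second-generation Ru benzylidene metathesis catalyst (5 mol%), toluene, 80 °C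
Reagents that add atoms: ethylene, C=C
Why: Ene–yne cross-metathesis of a terminal alkyne with ethylene gives the 2-substituted 1,3-butadiene directly (ethylene supplies C15 and C16), the ethylene atmosphere suppresses secondary metathesis of the diene, and free hydroxyl groups are tolerated.

**Step 13**
Reactants: 18 labda-13(16),14-diene-8α,19-diol; 19 (E)-4-acetoxy-3-methoxycinnamic acid
Product: 20 8α-hydroxylabda-13(16),14-dien-19-yl (E)-4-acetoxy-3-methoxycinnamate
Conditions: DCC, DMAP, CH2Cl2, rt
Reagents that add atoms: none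
Why: Steglich esterification acylates only the primary C19 hydroxyl, the tertiary C8 hydroxyl being unreactive towards the acylpyridinium, and the phenol of the acid is masked as its acetate to prevent self-acylation, with retention of the E-alkene.

**Step 14**
Reactants: 20 8α-hydroxylabda-13(16),14-dien-19-yl (E)-4-acetoxy-3-methoxycinnamate
Product: 21 8α-hydroxylabda-13(16),14-dien-19-yl (E)-ferulate (target, 4S,5R,8R,9R,10S)
Conditions: pyrrolidine, CH2Cl2, rt
Reagents that add atoms: none
Why: Aminolysis of the aryl acetate by pyrrolidine is much faster than attack on the alkyl cinnamate ester or conjugate addition to the electron-rich cinnamate, so the phenol is released without touching the C19 ester or the diene.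

**Compound list**

1 | geranyl bromide, (2E)-1-bromo-3,7-dimethylocta-2,6-diene | CC(C)=CCC/C(C)=C/CBr | starting material
2 | tert-butyl acetate | CC(=O)OC(C)(C)C | starting material
3 | tert-butyl (4E)-5,9-dimethyldeca-4,8-dienoate | CC(C)=CCC/C(C)=C/CCC(=O)OC(C)(C)C | intermediate
4 | tert-butyl (4E,8E)-10-hydroxy-5,9-dimethyldeca-4,8-dienoate | OC/C(C)=C/CC/C(C)=C/CCC(=O)OC(C)(C)C | intermediate
5 | tert-butyl (4E,8E)-10-bromo-5,9-dimethyldeca-4,8-dienoate | BrC/C(C)=C/CC/C(C)=C/CCC(=O)OC(C)(C)C | intermediate
6 | (−)-8-phenylmenthol, (1R,2S,5R)-5-methyl-2-(2-phenylpropan-2-yl)cyclohexan-1-ol | O[C@@H]1C[C@H](C)CC[C@H]1C(C)(C)c2ccccc2 | starting material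
7 | ethyl 2-methyl-3-oxobutanoate | CCOC(=O)C(C)C(C)=O | starting material
8 | (1R,2S,5R)-8-phenylmenthyl 2-methyl-3-oxobutanoate (both α-epimers) | CC(=O)C(C)C(=O)O[C@@H]1C[C@H](C)CC[C@H]1C(C)(C)c2ccccc2 | intermediate
9 | 14-tert-butyl 1-[(1R,2S,5R)-8-phenylmenthyl] (6E,10E)-2,6,10-trimethyl-3-oxotetradeca-6,10-dienedioate (both α-epimers) | CC(C(=O)CC/C(C)=C/CC/C(C)=C/CCC(=O)OC(C)(C)C)C(=O)O[C@@H]1C[C@H](C)CC[C@H]1C(C)(C)c2ccccc2 | intermediate
10 | bicyclic tertiary C8 radical (rings A and B closed, tert-butyl ester still open) | CC(C)(C)OC(=O)CC[C@@H]1[C@@]2(C)CCC(=O)[C@](C)(C(=O)O[C@@H]3C[C@H](C)CC[C@H]3C(C)(C)c4ccccc4)[C@@H]2CC[C]1C | intermediate (not isolated)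
11 | (1R,2S,5R)-8-phenylmenthyl 3-oxo-14,15,16-trinorlabdan-13,8α-olid-19-oate (4α-CH3, 4β-ester, 5α-H, 10β-CH3, 9α-H, 8β-CH3) | O=C1CC[C@@H]2[C@@]3(C)CCC(=O)[C@](C)(C(=O)O[C@@H]4C[C@H](C)CC[C@H]4C(C)(C)c5ccccc5)[C@@H]3CC[C@@]2(C)O1 | intermediate
12 | C3 ethylene dithioketal of 11 | O=C1CC[C@@H]2[C@@]3(C)CCC4(SCCS4)[C@](C)(C(=O)O[C@@H]5C[C@H](C)CC[C@H]5C(C)(C)c6ccccc6)[C@@H]3CC[C@@]2(C)O1 | intermediate
13 | (1R,2S,5R)-8-phenylmenthyl 14,15,16-trinorlabdan-13,8α-olid-19-oate | O=C1CC[C@@H]2[C@@]3(C)CCC[C@](C)(C(=O)O[C@@H]4C[C@H](C)CC[C@H]4C(C)(C)c5ccccc5)[C@@H]3CC[C@@]2(C)O1 | intermediate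
14 | (1R,2S,5R)-8-phenylmenthyl 8α,13-epoxy-13-hydroxy-14,15,16-trinorlabdan-19-oate (lactol, both C13 epimers) | OC1CC[C@@H]2[C@@]3(C)CCC[C@](C)(C(=O)O[C@@H]4C[C@H](C)CC[C@H]4C(C)(C)c5ccccc5)[C@@H]3CC[C@@]2(C)O1 | intermediate
15 | (1R,2S,5R)-8-phenylmenthyl 8α-hydroxy-13-oxo-14,15,16-trinorlabdan-19-oate (open hydroxy aldehyde) | O=CCC[C@@H]1[C@@]2(C)CCC[C@](C)(C(=O)O[C@@H]3C[C@H](C)CC[C@H]3C(C)(C)c4ccccc4)[C@@H]2CC[C@@]1(C)O | intermediate (not isolated)
16 | (1R,2S,5R)-8-phenylmenthyl 8α-hydroxy-15,16-dinorlabd-13-yn-19-oate | C#CCC[C@@H]1[C@@]2(C)CCC[C@](C)(C(=O)O[C@@H]3C[C@H](C)CC[C@H]3C(C)(C)c4ccccc4)[C@@H]2CC[C@@]1(C)O | intermediate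
17 | 15,16-dinorlabd-13-yne-8α,19-diol | C#CCC[C@@H]1[C@@]2(C)CCC[C@](C)(CO)[C@@H]2CC[C@@]1(C)O | intermediate
18 | labda-13(16),14-diene-8α,19-diol | C=CC(=C)CC[C@@H]1[C@@]2(C)CCC[C@](C)(CO)[C@@H]2CC[C@@]1(C)O | intermediate
19 | (E)-4-acetoxy-3-methoxycinnamic acid (O-acetylferulic acid) | CC(=O)Oc1ccc(/C=C/C(=O)O)cc1OC | starting material
20 | 8α-hydroxylabda-13(16),14-dien-19-yl (E)-4-acetoxy-3-methoxycinnamate | C=CC(=C)CC[C@@H]1[C@@]2(C)CCC[C@](C)(COC(=O)/C=C/c3ccc(OC(C)=O)c(OC)c3)[C@@H]2CC[C@@]1(C)O | intermediate
21 | 8α-hydroxylabda-13(16),14-dien-19-yl (E)-ferulate, (4S,5R,8R,9R,10S) | C=CC(=C)CC[C@@H]1[C@@]2(C)CCC[C@](C)(COC(=O)/C=C/c3ccc(O)c(OC)c3)[C@@H]2CC[C@@]1(C)O | target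

**Summary**

Total step count: 14.
Longest linear sequence: 13 steps (steps 1–3 and 5–14, from geranyl bromide).

Steps most likely to fail:

1. Step 6. The C8 radical may be diverted before the tethered ester closes (proton loss after oxidation, hydrogen abstraction, capture by acetic acid), or the ester may close on the β-face; face discrimination by the auxiliary in the first closure may also be incomplete, in which case the minor diastereomer is removed by chromatography at 11 or 13. The fallback sets out from 9 and comes back at 11. The cyclisation would be run with added Cu(OAc)2 (Mn(OAc)3, Cu(OAc)2, AcOH), the established terminating mode that turns the C8 radical into the exocyclic alkene and should give the 8(17)-ene keto diester F1. Mukaiyama hydration (Co(acac)2, PhSiH3, O2, THF) would then deliver the tertiary hydroxyl to the open α-face of C8 to give the 8α-hydroxy tert-butyl ester F2, and NaH in THF would close F2 to lactone 11 with loss of tert-butoxide.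

2. Step 7. Thioketalisation may stall at the hindered C3 carbonyl, and the Lewis acid may ionise the tertiary C8–O bond of the lactone (epimerisation or elimination at C8). The fallback sets out from 11 and comes back at 13. The ketone would be reduced with NaBH4 (MeOH/CH2Cl2, −20 °C) to the 3β-hydroxy lactone F3 (configuration at C3 immaterial), acylated with phenyl chlorothionoformate (pyridine, DMAP) to the O-phenyl thionocarbonate F4, and deoxygenated under Barton–McCombie conditions (Bu3SnH, AIBN, toluene, 90 °C) to give 13.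

3. Step 10. Homologation may be sluggish because the tertiary-alkoxy lactol stays closed while the diazophosphonate slowly decomposes. The fallback sets out from 14 and comes back at 18, and replaces the alkyne and metathesis route to the diene by carbonyl chemistry. Vinylmagnesium bromide (excess, THF, 0 °C) would open the lactol to the allylic diol F5 (both C13 epimers); MnO2 (CH2Cl2) would oxidise only the allylic secondary alcohol to the vinyl ketone F6; Wittig methylenation (Ph3P=CH2, THF, 0 °C) would give the diene ester F7; LiAlH4 (THF, reflux) would then release 18.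

**Further compounds**

F1 | step 6 | 13-tert-butyl 19-[(1R,2S,5R)-8-phenylmenthyl] 3-oxo-14,15,16-trinorlabd-8(17)-ene-13,19-dioate | CC(C)(C)OC(=O)CC[C@@H]1[C@@]2(C)CCC(=O)[C@](C)(C(=O)O[C@@H]3C[C@H](C)CC[C@H]3C(C)(C)c4ccccc4)[C@@H]2CCC1=C
F2 | step 6 | 13-tert-butyl 19-[(1R,2S,5R)-8-phenylmenthyl] 8α-hydroxy-3-oxo-14,15,16-trinorlabdane-13,19-dioate | CC(C)(C)OC(=O)CC[C@@H]1[C@@]2(C)CCC(=O)[C@](C)(C(=O)O[C@@H]3C[C@H](C)CC[C@H]3C(C)(C)c4ccccc4)[C@@H]2CC[C@@]1(C)O
F3 | step 7 | (1R,2S,5R)-8-phenylmenthyl 3β-hydroxy-14,15,16-trinorlabdan-13,8α-olid-19-oate | O=C1CC[C@@H]2[C@@]3(C)CC[C@H](O)[C@](C)(C(=O)O[C@@H]4C[C@H](C)CC[C@H]4C(C)(C)c5ccccc5)[C@@H]3CC[C@@]2(C)O1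
F4 | step 7 | (1R,2S,5R)-8-phenylmenthyl 3β-(phenoxycarbonothioyloxy)-14,15,16-trinorlabdan-13,8α-olid-19-oate | O=C1CC[C@@H]2[C@@]3(C)CC[C@H](OC(=S)Oc6ccccc6)[C@](C)(C(=O)O[C@@H]4C[C@H](C)CC[C@H]4C(C)(C)c5ccccc5)[C@@H]3CC[C@@]2(C)O1
F5 | step 10 | (1R,2S,5R)-8-phenylmenthyl 8α,13-dihydroxy-16-norlabd-14-en-19-oate (both C13 epimers) | C=CC(O)CC[C@@H]1[C@@]2(C)CCC[C@](C)(C(=O)O[C@@H]3C[C@H](C)CC[C@H]3C(C)(C)c4ccccc4)[C@@H]2CC[C@@]1(C)O
F6 | step 10 | (1R,2S,5R)-8-phenylmenthyl 8α-hydroxy-13-oxo-16-norlabd-14-en-19-oate | C=CC(=O)CC[C@@H]1[C@@]2(C)CCC[C@](C)(C(=O)O[C@@H]3C[C@H](C)CC[C@H]3C(C)(C)c4ccccc4)[C@@H]2CC[C@@]1(C)O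
F7 | step 10 | (1R,2S,5R)-8-phenylmenthyl 8α-hydroxylabda-13(16),14-dien-19-oate | C=CC(=C)CC[C@@H]1[C@@]2(C)CCC[C@](C)(C(=O)O[C@@H]3C[C@H](C)CC[C@H]3C(C)(C)c4ccccc4)[C@@H]2CC[C@@]1(C)O
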